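## Structural features

The target is a single carbocycle, a cyclohex-2-en-1-one. It is numbered here C1 (ketone carbon), C2 (bearing the hydroxymethyl carbon C7), C3 (vinylic CH), C4 (propanoate), C5 (isopropyl) and C6 ((E)-4-hydroxy-2-methylbut-2-enoate). The stereocentres C4, C5 and C6 are contiguous: the C4 oxygen is cis to isopropyl and the C6 oxygen is trans to it, (4S,5S,6R) in this numbering. Four oxygen functions must be told apart: two secondary esters of different acids and two free primary allylic hydroxyls (C7 and the end of the side-chain acid). The molecule is fragile in three ways: a dienol towards C6 that loses the allylic C4 acyloxy group gives a phenol, C6–H is α to the ketone and can epimerise, and acyl groups can migrate once hydroxyls are free. The real difficulty is therefore the ordered introduction of four differentiated oxygens around a sensitive enone, not the ring itself. The key step exploits the unit C1(=O)–C2–C7H2–OH: a β-hydroxy ketone is an unmasked 2-isoxazoline, so C1–C2 and O–C7 can be formed together by adding a nitrile oxide at C1 across a C2=C7 alkene. An oxygen leaving group on C3 then gives the C2=C3 enone.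

## Logic of the disconnections

27 to 26: only the two O–Si bonds are cut. Both primary hydroxyls are hidden while the esters are built. The forward step must remove silicon without touching two esters, an α-acyloxy ketone and a γ-acyloxy enone, which calls for buffered fluoride.

26 to 20 + 24: the acyl C–O bond at the C6 oxygen is cut. The five-carbon acid is an independent fragment, so the route becomes convergent. The forward step must acylate a hindered secondary α-ketol without epimerising C6.

24 to 23 to 21 + 22: the C2=C3 alkene of the acid is cut and its carboxyl is masked as an ethyl ester. This reduces the side chain to two commercial pieces. The forward steps must give E geometry and hydrolyse the ester while the silyl ether stays.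

20 to 19 to 18: the C6–O bond is cut. C6 is the α′ carbon of the enone, and both neighbouring substituents (C5 isopropyl, C4 propanoate) lie on one face, so an oxidant should enter trans to isopropyl. The silylation that makes the enol ether also caps the C7 hydroxyl, saving a protection step. The forward step must enolise towards C6 and not C4, and must not ionise the C4 propanoate.

18 to 17 to 16 to 15: the C2=C3 π bond is traced back to a propanoate on C3, and the unit C1(=O)–C2–C7–OH to the C=N and N–O bonds of 15. A carboxylate β to the ketone leaves under mild base while the C7 hydroxyl stays, and the second propanoate is already the C4 ester of 27. The forward step needs an N–O cleavage that cannot hydrogenate the new alkene, and an elimination faster than acyl migration to the C7 hydroxyl.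

15 to 14 to 13: the two acyl C–O bonds are cut and the diol is tied back as the isopropylidene acetal. The acetal is the right group for the organometallic steps. As a trans-fused ring, however, it would hold the C3–O bond equatorial, nearly in the plane of a C1–C2 enolate, and so would be a poor leaving group. It is therefore exchanged here rather than eliminated directly.

13 to 12 to 11 to 10 (key): C1–C2 and O–C7 are cut. Two rings and one stereocentre disappear and an acyclic chain remains. The forward step relies on the four-atom tether C6–C5–C4–C3 for fused regiochemistry and on dilution against dimerisation.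

10 to 9 to 8: the C=N bond is cut to the aldehyde, which is taken back to the ester oxidation level. No skeletal change; the forward steps must stop the reduction at the aldehyde.

8 to 7 to 5 + 6: the C5–isopropyl bond is cut. C5 is β to the ester carbonyl and next to the C4 oxygen, which can direct the addition. The forward step must deliver isopropyl anti to that oxygen.

5 to 3 + 4: the enoate C=C (future C5–C6) is cut. 3 is C2-symmetric, so either vinyl group gives the same product. The forward step must stop after one metathesis.

3 to 1 + 2: the acetal C–O bonds are cut. 1 supplies C3 and C4 with their oxygens in the correct absolute configuration.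

## Other disconnections considered

Alternative 1: The cut removes C4–C5 and C1–C6 together. In the forward sense (1E)-buta-1,3-dien-1-yl acetate A1 and 3-[(2E)-3-(benzoyloxy)prop-2-enoyl]-1,3-oxazolidin-2-one A2 would combine in a [4+2] cycloaddition under the cationic bis(oxazoline) copper complex [Cu(tBu-box)](SbF6)2 to give cyclohexene A3.
- In favour: the endo rule should place the C4 acetoxy group cis to the C5 carbonyl, the E geometry of A2 should place the C6 benzoate trans, and the ligand should fix the absolute sense. All three stereocentres would come from achiral materials in one catalytic step. On stereochemical economy this is better than the chosen plan, which uses a chiral-pool diol and two substrate-controlled steps.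
- Against: A3 is far from 27 in functionality. C5 carries an imide carbonyl where isopropyl is needed (two methyl additions and a deoxygenation beside two esters and a ring alkene). That carbonyl is flanked by two β-acyloxy groups and invites elimination on enolisation. C1 is a methylene that needs allylic oxidation, C2 lacks C7 (a Morita–Baylis–Hillman-type hydroxymethylation of the later enone), and acetate and benzoate must be exchanged for the real acyl groups.
- Comparison: both key steps are concerted cycloadditions that close the six-membered ring. The A3 step forms two skeletal bonds against one in step 6, but step 6 also delivers C7 and the C1 oxygen at the right oxidation level. The corrections after A3 would probably outnumber the eight steps after 13.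

Alternative 2: The cut is C5–C6. In the forward sense 1-(furan-2-yl)-2-methylpropan-1-ol A4, heated in water with Dy(OTf)3 or ZnCl2, would add water, open the furan and close by conrotatory 4π electrocyclisation to (4S,5R)-4-hydroxy-5-isopropylcyclopent-2-en-1-one A5.
- In favour: A4 is one Grignard addition from furfural, the conrotatory closure fixes the trans relation that becomes C5/C6 without reagent control, and no protecting group is needed. On brevity to a stereodefined ring and on cost this is better than the chosen plan, which needs six steps to reach 13.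
- Against: A5 would be racemic unless resolved or made by an asymmetric variant, whereas the chosen plan takes its absolute configuration from 1. The ring is five-membered, so C2 with C7 must be inserted between C1 and C3 by a one-carbon ring expansion of uncertain regiochemistry. The carbonyl of A5 sits at the future C4 and must be reduced cis to isopropyl, while C1 must be oxidised again.
- Comparison: a cationic electrocyclisation against a dipolar cycloaddition, both stereospecific, but the A5 step controls relative configuration only. With skeletal and redox corrections after the key step, the sequence should be longer and less certain.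

Alternative 3: The cut is C2=C3. Ring-closing metathesis of (5S,6S)-2-[(tert-butyldimethylsilyloxy)methyl]-5-isopropyl-6-(4-methoxybenzyloxy)octa-1,7-dien-3-one A6 with the second-generation Hoveyda–Grubbs catalyst would give (4R,5S)-5-isopropyl-4-(4-methoxybenzyloxy)-2-[(tert-butyldimethylsilyloxy)methyl]cyclohex-2-en-1-one A7.
- In favour: the C4/C5 pair comes from the same anti-selective cuprate addition, so on that point it is the equal of the chosen plan. The enone arrives directly with C7 silylated and C4 protected; no stereocentre is made and erased, and no N–O cleavage or elimination is needed. On directness of the enone construction it is better than the passage 13 to 18.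
- Against: the closure must form a trisubstituted, electron-poor alkene from a 1,1-disubstituted enone alkene, a slow metathesis. A6 is an α-methylene ketone prone to conjugate addition and polymerisation, and it must be assembled by adding a metallated allyl ether to an aldehyde and oxidising. Its oxygenated stereocentre is doubly allylic and less accessible than C2-symmetric 1. The 4-methoxybenzyl ether must later be exchanged for the propanoate and C6 must still be hydroxylated.
- Comparison: step counts should be similar. The chosen plan is stronger on availability and robustness of the acyclic precursor and uses the C3 oxygen of 1 as the leaving group. Alternative 3 is stronger on redox economy at the ring-forming stage.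

Key step: step 6

Remark: the configurations of 10 and 13 were checked atom by atom against 27 and no correction is needed (C4 R and C5 S in 10 are the 4S,5S centres of 27; only the CIP priorities change). 10 is used as its E/Z mixture and 13 as its expected major C2 epimer; neither matters, since C1 becomes the carbonyl carbon and C2 becomes sp2 in step 8.

## Steps

Step 1
Reactants: 1 (3R,4R)-hexa-1,5-diene-3,4-diol; 2 2,2-dimethoxypropane
Product: 3 (4R,5R)-4,5-diethenyl-2,2-dimethyl-1,3-dioxolane
Conditions: p-TsOH·H2O (cat.), CH2Cl2, rt; careful concentration (volatile product)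
Reagents that add atoms: none
Why: Acid-catalysed transacetalisation of the threo-1,2-diol gives the trans-dioxolane; no stereocentre is touched.

Step 2
Reactants: 3 (4R,5R)-4,5-diethenyl-2,2-dimethyl-1,3-dioxolane; 4 ethyl acrylate
Product: 5 ethyl (2E)-3-[(4R,5R)-5-ethenyl-2,2-dimethyl-1,3-dioxolan-4-yl]prop-2-enoate
Conditions: 3 (3 equiv), 4 (1 equiv), second-generation Hoveyda–Grubbs catalyst RuCl2(H2IMes)(=CH-C6H4-2-OiPr) (3 mol %), CH2Cl2, 40 °C; excess 3 recovered
Reagents that add atoms: none
Why: Olefin cross-metathesis; with the acrylate limiting and C2-symmetric 3 in excess (either vinyl group gives the same product) the second metathesis is held back, and the conjugated alkene forms with E geometry under thermodynamic control.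

Step 3
Reactants: 5 ethyl (2E)-3-[(4R,5R)-5-ethenyl-2,2-dimethyl-1,3-dioxolan-4-yl]prop-2-enoate; 6 isopropylmagnesium chloride
Product: 8 ethyl (3S)-3-[(4R,5R)-5-ethenyl-2,2-dimethyl-1,3-dioxolan-4-yl]-4-methylpentanoate, via silyl ketene acetal 7 (not isolated)
Conditions: iPrMgCl (3 equiv), CuBr·SMe2 (1.5 equiv), TMSCl (3 equiv), THF, −78 °C; then aq. NH4Cl
Reagents that add atoms: none
Why: Copper-mediated conjugate addition of the Grignard reagent with in situ silylation of the enolate to 7; the γ-oxygenated (E)-enoate reacts in the Felkin–Anh-type conformer with the γ C–O bond anti to the incoming copper, so isopropyl is delivered anti to the dioxolane oxygen and the new centre (future C5) is S, cis to the C4 oxygen once the ring is closed.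

Step 4
Reactants: 8 ethyl (3S)-3-[(4R,5R)-5-ethenyl-2,2-dimethyl-1,3-dioxolan-4-yl]-4-methylpentanoate
Product: 9 (3S)-3-[(4R,5R)-5-ethenyl-2,2-dimethyl-1,3-dioxolan-4-yl]-4-methylpentanal
Conditions: iBu2AlH (1.05 equiv), CH2Cl2, −78 °C; MeOH, then aq. potassium sodium tartrate
Reagents that add atoms: none
Why: Partial reduction of the ester at −78 °C, where the tetrahedral aluminium hemiacetal survives until work-up; the stereocentre is β to the carbonyl and cannot epimerise.

Step 5
Reactants: 9 (3S)-3-[(4R,5R)-5-ethenyl-2,2-dimethyl-1,3-dioxolan-4-yl]-4-methylpentanal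
Product: 10 (3S)-3-[(4R,5R)-5-ethenyl-2,2-dimethyl-1,3-dioxolan-4-yl]-4-methylpentanal oxime
Conditions: NH2OH·HCl, NaOAc, EtOH/H2O, rt
Reagents that add atoms: hydroxylamine hydrochloride, NO.Cl
Why: Condensation of the aldehyde with hydroxylamine under acetate buffering, mild enough for the acetonide; both oxime isomers give the same nitrile oxide.

Step 6
Reactants: 10 (3S)-3-[(4R,5R)-5-ethenyl-2,2-dimethyl-1,3-dioxolan-4-yl]-4-methylpentanal oxime
Product: 13 (3aR,4R,5R,6S)-6-isopropyl-4,5-(isopropylidenedioxy)-3,3a,4,5,6,7-hexahydro-2,1-benzisoxazole, via hydroximoyl chloride 11 (not isolated), via nitrile oxide 12 (not isolated)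
Conditions: aq. NaOCl (slow addition), CH2Cl2 (0.01 M), 0 °C → rt
Reagents that add atoms: none
Why: Hypochlorite chlorinates the aldoxime carbon to 11, which loses HCl to nitrile oxide 12; this adds to the tethered terminal alkene in a concerted, suprafacial [3+2] cycloaddition. The closest known reaction type is the intramolecular nitrile oxide–alkene cycloaddition of sugar-derived hex-5-enyl nitrile oxides to cyclohexane-fused 2-isoxazolines. The carbocycle closes by C1–C2 bond formation in a 6-exo mode (C7 stays outside the six-membered ring), and the isoxazoline closes by O–C7 bond formation in the fused mode, because the bridged mode would need a seven-membered carbocycle with a bridgehead C=N bond. The new stereocentre C2 is set by a chair-like transition state in which the trans-dioxolane holds the C3 and C4 oxygens equatorial and the alkene pseudo-equatorial, so C2–H should end trans to C3–H (3aR); isopropyl is axial in this chair, which costs rate but not selectivity. This centre needs no control, because C2 becomes sp2 in step 8. The selectivities that matter are regiochemistry, secured by the four-atom tether C6–C5–C4–C3, and cyclisation over dimerisation of 12 to a furoxan, secured by dilution and slow addition of the oxidant. C4 and C5 are spectators and cannot epimerise here.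

Step 7
Reactants: 13 (3aR,4R,5R,6S)-6-isopropyl-4,5-(isopropylidenedioxy)-3,3a,4,5,6,7-hexahydro-2,1-benzisoxazole
Product: 15 (3aR,4R,5R,6S)-6-isopropyl-3,3a,4,5,6,7-hexahydro-2,1-benzisoxazole-4,5-diyl dipropanoate, via isoxazoline diol 14 (not isolated)
Conditions: AcOH/H2O (4:1), 50 °C; evaporate (toluene); then (EtCO)2O, pyridine, DMAP (cat.), CH2Cl2, rt
Reagents that add atoms: propanoic anhydride, CCC(=O)OC(=O)CC
Why: The strained trans-fused acetonide is hydrolysed by aqueous acetic acid, to which the 2-isoxazoline is inert, and the crude diol is esterified by DMAP-catalysed acyl transfer with retention at C3 and C4; this replaces an acetal oxygen that would be badly aligned for β-elimination by a carboxylate leaving group at C3 and installs the C4 ester of the target.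

Step 8
Reactants: 15 (3aR,4R,5R,6S)-6-isopropyl-3,3a,4,5,6,7-hexahydro-2,1-benzisoxazole-4,5-diyl dipropanoate
Product: 18 (4R,5S)-2-(hydroxymethyl)-5-isopropyl-4-(propanoyloxy)cyclohex-2-en-1-one, via hydroxy imine 16 (not isolated), via hydroxy ketone 17 (not isolated)
Conditions: Mo(CO)6, MeCN/H2O (15:1), 80 °C; cool, then Et3N, rt
Reagents that add atoms: water, O
Why: Zerovalent molybdenum cleaves the N–O bond reductively and water hydrolyses imine 16 to β-hydroxy ketone 17 (no H2 is present, so the alkene formed next cannot be hydrogenated); Et3N then removes the C2 proton and the C3 propanoate leaves in an E1cB elimination, far easier than loss of the C7 hydroxyl, which erases C2 and C3 and leaves C4 and C5 untouched.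

Step 9
Reactants: 18 (4R,5S)-2-(hydroxymethyl)-5-isopropyl-4-(propanoyloxy)cyclohex-2-en-1-one
Product: 19 (1R,6R)-4-(tert-butyldimethylsilyloxy)-3-[(tert-butyldimethylsilyloxy)methyl]-6-isopropylcyclohexa-2,4-dien-1-yl propanoate
Conditions: TBSOTf (2.4 equiv), Et3N (4 equiv), CH2Cl2, −78 → 0 °C
Reagents that add atoms: tert-butyldimethylsilyl trifluoromethanesulfonate, CC(C)(C)[Si](C)(C)OS(=O)(=O)C(F)(F)F
Why: Soft enolisation: the silyl triflate silylates the primary hydroxyl and activates the carbonyl, and Et3N removes the accessible α′ proton at C6 rather than the hindered γ proton at C4, giving the cross-conjugated 2-silyloxydiene; the ester is not enolised and no stereocentre is formed.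

Step 10
Reactants: 19 (1R,6R)-4-(tert-butyldimethylsilyloxy)-3-[(tert-butyldimethylsilyloxy)methyl]-6-isopropylcyclohexa-2,4-dien-1-yl propanoate
Product: 20 (4S,5R,6R)-6-hydroxy-5-isopropyl-4-(propanoyloxy)-2-[(tert-butyldimethylsilyloxy)methyl]cyclohex-2-en-1-one
Conditions: OsO4 (2 mol %), N-methylmorpholine N-oxide, acetone/H2O, 0 °C
Reagents that add atoms: N-methylmorpholine N-oxide, C[N+]1([O-])CCOCC1 (oxygen relayed by OsO4); water, O
Why: OsO4 adds to the electron-rich silyl enol ether C1=C6 in preference to the trisubstituted C2=C3 bond, and hydrolysis of the osmate with loss of silanol gives the α′-hydroxy ketone (osmylation variant of the Rubottom oxidation); the reagent approaches C6 on the face opposite to the neighbouring isopropyl group and the C4 propanoate, setting C6–O trans to isopropyl (6R).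

Step 11
Reactants: 21 (tert-butyldimethylsilyloxy)acetaldehyde; 22 ethyl 2-(triphenylphosphoranylidene)propanoate
Product: 23 ethyl (2E)-4-(tert-butyldimethylsilyloxy)-2-methylbut-2-enoate
Conditions: CH2Cl2, rt
Reagents that add atoms: none
Why: Wittig olefination with a stabilised, α-branched ylide, which gives the (E)-trisubstituted enoate.

Step 12
Reactants: 23 ethyl (2E)-4-(tert-butyldimethylsilyloxy)-2-methylbut-2-enoate
Product: 24 (2E)-4-(tert-butyldimethylsilyloxy)-2-methylbut-2-enoic acid
Conditions: LiOH, THF/H2O, rt; then aq. HCl to pH 4, 0 °C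
Reagents that add atoms: lithium hydroxide, [Li+].[OH-]
Why: Saponification at room temperature, which a primary tert-butyldimethylsilyl ether withstands; cold acidification to pH 4 avoids desilylation.

Step 13
Reactants: 20 (4S,5R,6R)-6-hydroxy-5-isopropyl-4-(propanoyloxy)-2-[(tert-butyldimethylsilyloxy)methyl]cyclohex-2-en-1-one; 24 (2E)-4-(tert-butyldimethylsilyloxy)-2-methylbut-2-enoic acid
Product: 26 (1R,5S,6S)-3-[(tert-butyldimethylsilyloxy)methyl]-6-isopropyl-2-oxo-5-(propanoyloxy)cyclohex-3-en-1-yl (2E)-4-(tert-butyldimethylsilyloxy)-2-methylbut-2-enoate, via mixed anhydride 25 (not isolated)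
Conditions: 24, 2,4,6-trichlorobenzoyl chloride, Et3N, toluene, rt; then 20, DMAP, rt
Reagents that add atoms: none
Why: Yamaguchi esterification: DMAP attacks mixed anhydride 25 at the less hindered aliphatic carbonyl and the acylpyridinium acylates the hindered α-ketol; the C6–O bond is not broken, so configuration is retained, and the trans arrangement at C5/C6 should also be the thermodynamically preferred one.

Step 14
Reactants: 26 (1R,5S,6S)-3-[(tert-butyldimethylsilyloxy)methyl]-6-isopropyl-2-oxo-5-(propanoyloxy)cyclohex-3-en-1-yl (2E)-4-(tert-butyldimethylsilyloxy)-2-methylbut-2-enoate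
Product: 27 (1R,5S,6S)-3-(hydroxymethyl)-6-isopropyl-2-oxo-5-(propanoyloxy)cyclohex-3-en-1-yl (2E)-4-hydroxy-2-methylbut-2-enoate
Conditions: HF·pyridine, pyridine, THF, 0 °C → rt
Reagents that add atoms: none
Why: Fluoride-driven cleavage of both primary silyl ethers, buffered with pyridine so that the two esters, the γ-acyloxy enone and the α-acyloxy ketone are untouched; no stereocentre is involved.

## Compound list

1 | (3R,4R)-hexa-1,5-diene-3,4-diol | C=C[C@@H](O)[C@H](O)C=C | starting material
2 | 2,2-dimethoxypropane | COC(C)(C)OC | starting material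
3 | (4R,5R)-4,5-diethenyl-2,2-dimethyl-1,3-dioxolane | C=C[C@H]1OC(C)(C)O[C@@H]1C=C | intermediate
4 | ethyl acrylate | C=CC(=O)OCC | starting material
5 | ethyl (2E)-3-[(4R,5R)-5-ethenyl-2,2-dimethyl-1,3-dioxolan-4-yl]prop-2-enoate | C=C[C@H]1OC(C)(C)O[C@@H]1/C=C/C(=O)OCC | intermediate
6 | isopropylmagnesium chloride | CC(C)[Mg]Cl | starting material
7 | (4R,5R)-4-[(3R)-1-ethoxy-4-methyl-1-(trimethylsilyloxy)pent-1-en-3-yl]-5-ethenyl-2,2-dimethyl-1,3-dioxolane (silyl ketene acetal of 8, alkene geometry open) | C=C[C@H]1OC(C)(C)O[C@@H]1[C@H](C(C)C)C=C(OCC)O[Si](C)(C)C | intermediate (not isolated)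
8 | ethyl (3S)-3-[(4R,5R)-5-ethenyl-2,2-dimethyl-1,3-dioxolan-4-yl]-4-methylpentanoate | C=C[C@H]1OC(C)(C)O[C@@H]1[C@H](C(C)C)CC(=O)OCC | intermediate
9 | (3S)-3-[(4R,5R)-5-ethenyl-2,2-dimethyl-1,3-dioxolan-4-yl]-4-methylpentanal | C=C[C@H]1OC(C)(C)O[C@@H]1[C@H](C(C)C)CC=O | intermediate
10 | (3S)-3-[(4R,5R)-5-ethenyl-2,2-dimethyl-1,3-dioxolan-4-yl]-4-methylpentanal oxime (E isomer drawn) | C=C[C@H]1OC(C)(C)O[C@@H]1[C@H](C(C)C)C/C=N/O | intermediate
11 | (3S)-3-[(4R,5R)-5-ethenyl-2,2-dimethyl-1,3-dioxolan-4-yl]-N-hydroxy-4-methylpentanimidoyl chloride | C=C[C@H]1OC(C)(C)O[C@@H]1[C@H](C(C)C)CC(Cl)=NO | intermediate (not isolated)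
12 | (3S)-3-[(4R,5R)-5-ethenyl-2,2-dimethyl-1,3-dioxolan-4-yl]-4-methylpentanenitrile oxide | C=C[C@H]1OC(C)(C)O[C@@H]1[C@H](C(C)C)CC#[N+][O-] | intermediate (not isolated)
13 | (3aR,4R,5R,6S)-6-isopropyl-4,5-(isopropylidenedioxy)-3,3a,4,5,6,7-hexahydro-2,1-benzisoxazole | CC(C)[C@@H]1CC2=NOC[C@@H]2[C@H]3OC(C)(C)O[C@H]13 | intermediate
14 | (3aR,4R,5R,6S)-6-isopropyl-3,3a,4,5,6,7-hexahydro-2,1-benzisoxazole-4,5-diol | CC(C)[C@@H]1CC2=NOC[C@@H]2[C@@H](O)[C@@H]1O | intermediate (not isolated)
15 | (3aR,4R,5R,6S)-6-isopropyl-3,3a,4,5,6,7-hexahydro-2,1-benzisoxazole-4,5-diyl dipropanoate | CC(C)[C@@H]1CC2=NOC[C@@H]2[C@@H](OC(=O)CC)[C@@H]1OC(=O)CC | intermediate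
16 | (2R,3R,4R,5S)-2-(hydroxymethyl)-1-imino-5-isopropylcyclohexane-3,4-diyl dipropanoate | CC(C)[C@@H]1CC(=N)[C@H](CO)[C@@H](OC(=O)CC)[C@@H]1OC(=O)CC | intermediate (not isolated)
17 | (2R,3R,4R,5S)-2-(hydroxymethyl)-5-isopropyl-3,4-bis(propanoyloxy)cyclohexan-1-one | CC(C)[C@@H]1CC(=O)[C@H](CO)[C@@H](OC(=O)CC)[C@@H]1OC(=O)CC | intermediate (not isolated)
18 | (4R,5S)-2-(hydroxymethyl)-5-isopropyl-4-(propanoyloxy)cyclohex-2-en-1-one | CCC(=O)O[C@H]1C=C(CO)C(=O)C[C@H]1C(C)C | intermediate
19 | (1R,6R)-4-(tert-butyldimethylsilyloxy)-3-[(tert-butyldimethylsilyloxy)methyl]-6-isopropylcyclohexa-2,4-dien-1-yl propanoate | CCC(=O)O[C@H]1C=C(CO[Si](C)(C)C(C)(C)C)C(O[Si](C)(C)C(C)(C)C)=C[C@H]1C(C)C | intermediate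
20 | (4S,5R,6R)-6-hydroxy-5-isopropyl-4-(propanoyloxy)-2-[(tert-butyldimethylsilyloxy)methyl]cyclohex-2-en-1-one | CCC(=O)O[C@H]1C=C(CO[Si](C)(C)C(C)(C)C)C(=O)[C@H](O)[C@H]1C(C)C | intermediate
21 | (tert-butyldimethylsilyloxy)acetaldehyde | CC(C)(C)[Si](C)(C)OCC=O | starting material
22 | ethyl 2-(triphenylphosphoranylidene)propanoate | CCOC(=O)C(C)=P(c1ccccc1)(c1ccccc1)c1ccccc1 | starting material
23 | ethyl (2E)-4-(tert-butyldimethylsilyloxy)-2-methylbut-2-enoate | CCOC(=O)/C(C)=C/CO[Si](C)(C)C(C)(C)C | intermediate
24 | (2E)-4-(tert-butyldimethylsilyloxy)-2-methylbut-2-enoic acid | OC(=O)/C(C)=C/CO[Si](C)(C)C(C)(C)C | intermediate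
25 | (2E)-4-(tert-butyldimethylsilyloxy)-2-methylbut-2-enoic 2,4,6-trichlorobenzoic anhydride | Clc1cc(Cl)c(C(=O)OC(=O)/C(C)=C/CO[Si](C)(C)C(C)(C)C)c(Cl)c1 | intermediate (not isolated)
26 | (1R,5S,6S)-3-[(tert-butyldimethylsilyloxy)methyl]-6-isopropyl-2-oxo-5-(propanoyloxy)cyclohex-3-en-1-yl (2E)-4-(tert-butyldimethylsilyloxy)-2-methylbut-2-enoate | CCC(=O)O[C@H]1C=C(CO[Si](C)(C)C(C)(C)C)C(=O)[C@H](OC(=O)/C(C)=C/CO[Si](C)(C)C(C)(C)C)[C@H]1C(C)C | intermediate
27 | (1R,5S,6S)-3-(hydroxymethyl)-6-isopropyl-2-oxo-5-(propanoyloxy)cyclohex-3-en-1-yl (2E)-4-hydroxy-2-methylbut-2-enoate | CCC(=O)O[C@H]1C=C(CO)C(=O)[C@H](OC(=O)/C(C)=C/CO)[C@H]1C(C)C | target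

## Step count and least certain steps

Total: 14 steps. Longest linear sequence: 12 steps (steps 1 to 10, 13 and 14); the acid branch is 2 steps (11 and 12).

**Step 6 (key step).** Ring closure may be too slow, so that dimerisation of the nitrile oxide takes over. The chair must carry isopropyl axial and must close a six-membered ring trans-fused to the dioxolane.

**Step 9.** Enolisation may go towards C4 (γ-deprotonation), or the silyl triflate may ionise the allylic propanoate of the dienol ether and cause aromatisation.
- Fallback, from 18, returning at 20: deprotonate twice with LiN(SiMe3)2 (2.2 equiv, THF, −78 °C) to the dilithium alkoxide–enolate of 18 F1; kinetic deprotonation of a cyclohexenone occurs at α′.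
- Hydroxylate with 2-(phenylsulfonyl)-3-phenyloxaziridine on the face opposite to isopropyl to give (4S,5R,6R)-6-hydroxy-2-(hydroxymethyl)-5-isopropyl-4-(propanoyloxy)cyclohex-2-en-1-one F2.
- Selective silylation of the primary hydroxyl (TBSCl, imidazole, CH2Cl2, −20 °C) returns 20.

**Step 8.** At 80 °C with the C7 hydroxyl free, the C3 propanoate may migrate to C7 before elimination, or the hydroxymethyl carbon may be lost by retro-aldol cleavage.
- Fallback, from 15, returning at 19: cleave the N–O bond cold with SmI2 (THF, 0 °C; then aqueous B(OH)3) and isolate 17.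
- Silylate at once (TBSOTf, 2,6-lutidine, CH2Cl2, −78 °C) to (2R,3R,4R,5S)-2-[(tert-butyldimethylsilyloxy)methyl]-5-isopropyl-3,4-bis(propanoyloxy)cyclohexan-1-one F3, in which migration is impossible.
- DBU (CH2Cl2, 0 °C) eliminates the C3 propanoate to (4R,5S)-2-[(tert-butyldimethylsilyloxy)methyl]-5-isopropyl-4-(propanoyloxy)cyclohex-2-en-1-one F4. TBSOTf/Et3N as in step 9 then gives 19.

**Step 10.** Facial selectivity at C6 may be poor if the diene ring flattens and the bias from C4 and C5 weakens; over-oxidation of C2=C3 is a lesser risk.
- Fallback, from 19, returning at 26: separate any (4S,5R,6S)-6-hydroxy-5-isopropyl-4-(propanoyloxy)-2-[(tert-butyldimethylsilyloxy)methyl]cyclohex-2-en-1-one F5 and esterify it with 24 under Mitsunobu conditions (PPh3, diisopropyl azodicarboxylate, toluene, 0 °C).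
- The carboxylate displaces the activated α-keto carbinol with inversion, entering anti to isopropyl, and gives 26 directly. Both C6 epimers then converge, 20 through step 13 and F5 through inversion.

## Further compounds

F1 | step 9 | dilithium alkoxide–enolate of 18 | CCC(=O)O[C@H]1C=C(CO[Li])C(O[Li])=C[C@H]1C(C)C
F2 | step 9 | (4S,5R,6R)-6-hydroxy-2-(hydroxymethyl)-5-isopropyl-4-(propanoyloxy)cyclohex-2-en-1-one | CCC(=O)O[C@H]1C=C(CO)C(=O)[C@H](O)[C@H]1C(C)C
F3 | step 8 | (2R,3R,4R,5S)-2-[(tert-butyldimethylsilyloxy)methyl]-5-isopropyl-3,4-bis(propanoyloxy)cyclohexan-1-one | CC(C)[C@@H]1CC(=O)[C@H](CO[Si](C)(C)C(C)(C)C)[C@@H](OC(=O)CC)[C@@H]1OC(=O)CC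
F4 | step 8 | (4R,5S)-2-[(tert-butyldimethylsilyloxy)methyl]-5-isopropyl-4-(propanoyloxy)cyclohex-2-en-1-one | CCC(=O)O[C@H]1C=C(CO[Si](C)(C)C(C)(C)C)C(=O)C[C@H]1C(C)C
F5 | step 10 | (4S,5R,6S)-6-hydroxy-5-isopropyl-4-(propanoyloxy)-2-[(tert-butyldimethylsilyloxy)methyl]cyclohex-2-en-1-one | CCC(=O)O[C@H]1C=C(CO[Si](C)(C)C(C)(C)C)C(=O)[C@@H](O)[C@H]1C(C)C
A1 | alternative 1 | (1E)-buta-1,3-dien-1-yl acetate | CC(=O)O/C=C/C=C
A2 | alternative 1 | 3-[(2E)-3-(benzoyloxy)prop-2-enoyl]-1,3-oxazolidin-2-one | O=C(/C=C/OC(=O)c1ccccc1)N1CCOC1=O
A3 | alternative 1 | 4-acetoxy-6-benzoyloxy-5-(2-oxooxazolidine-3-carbonyl)cyclohex-2-ene (target numbering, configured as the target) | CC(=O)O[C@H]1C=CC[C@H](OC(=O)c2ccccc2)[C@H]1C(=O)N3CCOC3=O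
A4 | alternative 2 | 1-(furan-2-yl)-2-methylpropan-1-ol | CC(C)C(O)c1ccco1
A5 | alternative 2 | (4S,5R)-4-hydroxy-5-isopropylcyclopent-2-en-1-one | O=C1C=C[C@H](O)[C@H]1C(C)C
A6 | alternative 3 | (5S,6S)-2-[(tert-butyldimethylsilyloxy)methyl]-5-isopropyl-6-(4-methoxybenzyloxy)octa-1,7-dien-3-one | C=C[C@H](OCc1ccc(OC)cc1)[C@H](C(C)C)CC(=O)C(=C)CO[Si](C)(C)C(C)(C)C
A7 | alternative 3 | (4R,5S)-5-isopropyl-4-(4-methoxybenzyloxy)-2-[(tert-butyldimethylsilyloxy)methyl]cyclohex-2-en-1-one | COc1ccc(CO[C@H]2C=C(CO[Si](C)(C)C(C)(C)C)C(=O)C[C@H]2C(C)C)cc1
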